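The rate constants stand for no real mixture; the result is computed.

Your flask, then.

solid substrate 0.40 M; coupling partner 1.00 equiv; time 20 s

    2 solid substrate → homo dimer (k1 = 0.080 L mol⁻¹ s⁻¹)
    solid substrate ⇌ dissolved substrate, rate k2*(cs2 - [dissolved substrate]) while solid is left; crystals form when [dissolved substrate] > cs2 (cs2 = 0.10 M, k2 = 0.32 s⁻¹)
    dissolved substrate + coupling partner → target (k3 = 28 L mol⁻¹ s⁻¹)
    target ⇌ isomer of the product (K4 = 4.3, k4 = 0.031 s⁻¹)

- midnight: doubling the amount of coupling partner, all else as stated
- dawn: doubling the dissolution coefficient of step 2, all else as stated
- summer: doubling the solubility in step 2, all else as stated

- in percentages every species weighs as the solid substrate in it: one homo dimer counts as two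
- a step written with two of one species runs at k times the square of its concentration and takes two of it each time
- as a solid, counted per litre of solution: solid substrate
- at the start none of the solid substrate is in solution
- run time (flask): 20 s

- the target standing at 20 s, as a percentage of the solid substrate charged
- the change that raises the amount of target at 20 s, in percent of the solid substrate charged most ("none" if none brings more than 2 percentage points) (midnight / dawn / summer / none)
- amount of target at 20 s, in percent of the solid substrate charged, after dawn

1. We compare rates at one moment. Dissolved substrate couples with a half-life of 0.062 s at charged concentrations, far shorter than the 2.17 s of dissolving. So at the charge dissolution is the rate-limiting step on the way to target, and the solid dissolves into the near-empty solution at about 0.0320 M s⁻¹, the dissolution coefficient times the solubility.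

2. At the start, homo dimer takes solid substrate at 0.0256 M s⁻¹. We call solid lost to homo dimer per solid dissolved the drain ratio: 0.800 at the start.

3. Now the drift. With dissolving held at that rate, the ratio follows [solid substrate] squared, so at 0.200 M it is 0.200. The homo dimer's share of the solid lost falls from 44.4% through 16.7% towards zero. Simpson's weighted mean of these shares puts 18.5% of the charge into homo dimer, leaving 81.5% for target plus isomer.

4. The relaxation half-life of target and isomer, 18.1 s, is shorter than the run of 20 s, so we expect target well below that total, and we stop there by hand.

5. Dawn and summer each double the dissolving rate into a near-empty solution, so each takes the starting drain ratio to 0.400. We therefore expect the same gain from both.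

6. Your forecast gives 52.5% of target, 54.3% after dawn, and names summer as best, at 55.3% of target, “a gain above 2 points”. Here we differ, since our ratio treats dawn and summer alike.

The flask gives 53.3% of target at 20 s, and 54.6% after dawn; the best change comes out as none. Homo dimer in the flask stands at 18.9% at 20.0 s. With the starting drain ratio at 0.400 in both changed flasks, target at 20 s rises by 1.3 percentage points after dawn and by 1.3 points after summer.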